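## Retrosynthetic overview
1. The (S)-lactol and the ring A phenol are released last by neutral hydrogenolysis of a (1S)-1-phenylethyl acetal and a benzyl ether. The C–O bond at the stereocentre is never broken.
2. The seven-membered ring is cut first at the lactone C–O (carbodiimide lactonisation) and then at the diaryl ether C–O (SNAr). This gives a ring B catechol (fragment 1) and a ring A aryl fluoride (fragment 2).
3. The hexasubstituted ring B is closed by an intramolecular aldol condensation/aromatisation of a diketo-dioxinone. The chain is built from a dioxinone, (benzyloxy)acetyl chloride and methyl dimethoxyacetate, so every O and C substituent arrives at the right oxidation level.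
4. Ring A comes from 3-fluoro-5-methylphenol by para-bromination, directed lithiation/formylation and carboxylation.
5. Order of ring formation: ring B carbocycle, five-membered lactol (phthalide) ring, diaryl ether, seven-membered lactone.

Assumption: the lactol carbon is (S) by CIP analysis of the given SMILES; because a free lactol can epimerise by ring–chain tautomerism in protic or basic media, it is carried as a stable acetal, released only in the last neutral step, and the product is handled cold.

## Fragment 1 (ring B)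

Step 1
Reactants: 1 2,2,6-trimethyl-4H-1,3-dioxin-4-one; 2 (benzyloxy)acetyl chloride
Product: 4 6-[3-(benzyloxy)-2-oxopropyl]-2,2-dimethyl-4H-1,3-dioxin-4-one, via lithium dienolate 3 (not isolated)
Conditions: 1 (2.1 equiv), LiN(SiMe3)2 (2.1 equiv), THF, −78 °C, 1 h; 2 (1.0 equiv), −78 °C, 2 h; cold 1 M HCl
Reagents that add atoms: none
Why: This is a gamma-selective C-acylation (vinylogous Claisen-type) of the dioxinone dienolate by an acid chloride, in which the second equivalent of dienolate takes up the acidic proton of the product and so prevents double acylation.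

Step 2
Reactants: 4 6-[3-(benzyloxy)-2-oxopropyl]-2,2-dimethyl-4H-1,3-dioxin-4-one; 5 methyl 2,2-dimethoxyacetate
Product: 7 6-[3-(benzyloxy)-5,5-dimethoxy-2,4-dioxopentyl]-2,2-dimethyl-4H-1,3-dioxin-4-one, via dilithium dianion 6 (not isolated)
Conditions: LiN(i-Pr)2 (3.3 equiv), THF, −78 to −40 °C; 5 (1.2 equiv), −78 to −20 °C; cold 1 M HCl to pH 4
Reagents that add atoms: none
Why: In this crossed Claisen condensation the dianion reacts at its more basic terminal carbon (the one bearing OBn) with an ester that does not self-condense, the third equivalent of base holds the product as its enolate, and the new CH(OBn) centre is enolisable and becomes sp2 in step 3.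

Step 3 (key ring closure)
Reactants: 7 6-[3-(benzyloxy)-5,5-dimethoxy-2,4-dioxopentyl]-2,2-dimethyl-4H-1,3-dioxin-4-one
Product: 9 6-(benzyloxy)-5-(dimethoxymethyl)-7-hydroxy-2,2-dimethyl-4H-1,3-benzodioxin-4-one, via cyclic aldol 8 (not isolated)
Conditions: Et3N (3 equiv), CH2Cl2, rt, 16 h
Reagents that add atoms: none
Why: In this intramolecular (vinylogous) aldol condensation the gamma-deprotonated dioxinone attacks through C-5 the activated alpha,alpha-dimethoxy ketone to close a six-membered ring, and loss of water plus enolisation give the aromatic ring B with five substituents fixed by the chain sequence while the base-only medium spares acetal and acetonide.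

Step 4
Reactants: 9 6-(benzyloxy)-5-(dimethoxymethyl)-7-hydroxy-2,2-dimethyl-4H-1,3-benzodioxin-4-one
Product: 11 6-(benzyloxy)-5-(dimethoxymethyl)-7-hydroxy-2,2-dimethyl-4-oxo-4H-1,3-benzodioxine-8-carbaldehyde, via salicyl alcohol 10 (not isolated)
Conditions: MgCl2 (3 equiv), Et3N (4 equiv), (CH2O)n (7 equiv), MeCN, reflux; cold aq. citric acid
Reagents that add atoms: formaldehyde (as paraformaldehyde), C=O
Why: In this Casnati–Skattebøl ortho-formylation the magnesium phenoxide delivers formaldehyde to the only free ring position (C-8, ortho to OH and to O-1), and a second formaldehyde oxidises the benzylic alkoxide by hydride transfer under conditions that leave acetal and acetonide intact.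

Step 5
Reactants: 11 6-(benzyloxy)-5-(dimethoxymethyl)-7-hydroxy-2,2-dimethyl-4-oxo-4H-1,3-benzodioxine-8-carbaldehyde
Product: 12 5-(dimethoxymethyl)-6,7-dihydroxy-2,2-dimethyl-4-oxo-4H-1,3-benzodioxine-8-carbaldehyde
Conditions: H2 (1 atm), 10% Pd/C, EtOAc, rt
Reagents that add atoms: none
Why: Catalytic hydrogenolysis removes the aryl benzyl ether, while the hydrogen-bonded salicylaldehyde-type CHO, the dimethyl acetal and the acetonide are inert in neutral EtOAc at 1 atm.

Step 6
Reactants: 12 5-(dimethoxymethyl)-6,7-dihydroxy-2,2-dimethyl-4-oxo-4H-1,3-benzodioxine-8-carbaldehyde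
Product: 14 rac-3,4,5,7-tetrahydroxy-1-oxo-1,3-dihydro-2-benzofuran-6-carbaldehyde, via dialdehyde 13 (not isolated)
Conditions: TFA–H2O–THF (2:1:2), 50 °C, Ar
Reagents that add atoms: water, O
Why: Acid hydrolysis cleaves the acetal and then the acetonide acylal (assisted by the hydrate of the neighbouring formyl group), after which ring–chain tautomerism of the 2-formylbenzoic acid closes the five-membered lactol, whose new centre forms racemic at this stage.

Step 7
Reactants: 14 rac-3,4,5,7-tetrahydroxy-1-oxo-1,3-dihydro-2-benzofuran-6-carbaldehyde; 15 (S)-1-phenylethanol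
Product: 16 4,5,7-trihydroxy-1-oxo-3-[(1S)-1-phenylethoxy]-1,3-dihydro-2-benzofuran-6-carbaldehyde (mixture of C-3 epimers)
Conditions: 15 (3 equiv), PPTS (10 mol%), 4 Å molecular sieves, THF–toluene, 45 °C
Reagents that add atoms: none
Why: This dehydrative pseudo-ester (acetal) formation is typical of 3-hydroxyphthalides; the doubly hydrogen-bonded 6-CHO does not acetalise, PPTS is too weak to ionise the benzylic alcohol, and the acetal centre forms as roughly 1:1 epimers that are left unseparated because the free 4-OH keeps them labile.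

## Fragment 2 (ring A)

Step 8
Reactants: 17 3-fluoro-5-methylphenol
Product: 18 1-(benzyloxy)-3-fluoro-5-methylbenzene
Conditions: BnBr, K2CO3, DMF, rt
Reagents that add atoms: benzyl bromide, BrCc1ccccc1
Why: This is a Williamson ether synthesis on an unhindered phenoxide.

Step 9
Reactants: 18 1-(benzyloxy)-3-fluoro-5-methylbenzene
Product: 19 5-(benzyloxy)-2-bromo-1-fluoro-3-methylbenzene
Conditions: NBS, MeCN, dark, 0 °C to rt
Reagents that add atoms: N-bromosuccinimide, O=C1CCC(=O)N1Br
Why: Ionic electrophilic aromatic bromination with NBS in MeCN goes para to the alkoxy group, as it does for 3-fluoro- and 3,5-dimethyl-substituted aryl ethers, and the dark polar medium suppresses benzylic bromination.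

Step 10
Reactants: 19 5-(benzyloxy)-2-bromo-1-fluoro-3-methylbenzene
Product: 21 6-(benzyloxy)-3-bromo-2-fluoro-4-methylbenzaldehyde, via aryllithium 20 (not isolated)
Conditions: LiN(i-Pr)2 (1.1 equiv), THF, −78 °C, 1 h; DMF, −78 to 0 °C; 1 M HCl
Reagents that add atoms: N,N-dimethylformamide, CN(C)C=O
Why: In this directed ortho-metalation the amide base removes the most acidic ring proton (flanked by F and OBn) without bromine–lithium exchange, −78 °C prevents LiF loss, and DMF traps the anion as the aldehyde.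

Step 11
Reactants: 21 6-(benzyloxy)-3-bromo-2-fluoro-4-methylbenzaldehyde
Product: 22 1-(benzyloxy)-4-bromo-2-(dimethoxymethyl)-3-fluoro-5-methylbenzene
Conditions: HC(OMe)3, TsOH·H2O (2 mol%), MeOH, 50 °C; Et3N quench
Reagents that add atoms: trimethyl orthoformate, COC(OC)OC
Why: Acid-catalysed acetalisation driven by the orthoester masks the aldehyde against the organolithium of the next step.

Step 12
Reactants: 22 1-(benzyloxy)-4-bromo-2-(dimethoxymethyl)-3-fluoro-5-methylbenzene
Product: 25 4-(benzyloxy)-2-fluoro-3-formyl-6-methylbenzoic acid, via aryllithium 23 (not isolated), via lithium carboxylate 24 (not isolated)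
Conditions: n-BuLi (1.05 equiv), THF, −78 °C, 15 min; CO2 (g), −78 °C to rt; 1 M HCl–THF, rt, 1 h
Reagents that add atoms: carbon dioxide, O=C=O; water, O
Why: Bromine–lithium exchange at −78 °C outruns any deprotonation or LiF elimination, carboxylation places the acid between F and CH3, and the acidic work-up hydrolyses the electron-rich dimethyl acetal in the same pot.

Step 13
Reactants: 25 4-(benzyloxy)-2-fluoro-3-formyl-6-methylbenzoic acid
Product: 26 allyl 4-(benzyloxy)-2-fluoro-3-formyl-6-methylbenzoate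
Conditions: allyl bromide, KHCO3, DMF, rt
Reagents that add atoms: allyl bromide, C=CCBr
Why: SN2 O-alkylation of the carboxylate avoids attack at the hindered acyl carbon, and the weak base leaves the activated C–F bond untouched.

## Union and endgame

Step 14
Reactants: 16 4,5,7-trihydroxy-1-oxo-3-[(1S)-1-phenylethoxy]-1,3-dihydro-2-benzofuran-6-carbaldehyde (epimer mixture); 26 allyl 4-(benzyloxy)-2-fluoro-3-formyl-6-methylbenzoate
Product: 27 allyl 4-(benzyloxy)-3-formyl-2-({(3S)-6-formyl-5,7-dihydroxy-1-oxo-3-[(1S)-1-phenylethoxy]-1,3-dihydro-2-benzofuran-4-yl}oxy)-6-methylbenzoate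
Conditions: 16 (1.0 equiv), 26 (1.1 equiv), Cs2CO3 (3.5 equiv), DMSO, 55 °C, Ar; cold aq. citric acid; SiO2 chromatography to separate the C-3 epimers
Reagents that add atoms: none
Why: In this SNAr the fluoride flanked by ester and formyl groups is displaced by the 4-phenoxide, the most basic and nucleophilic oxygen, because the 5- and 7-phenoxides are vinylogous carboxylates and any Smiles aryl shift returns to the isomer that leaves the more acidic 5-OH free; arylation also ends the phenoxide-assisted epimerisation at C-3, so the (3S,1'S) diastereomer is obtained pure by chromatography.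

Step 15
Reactants: 27 allyl ester diaryl ether (3S,1'S)
Product: 28 4-(benzyloxy)-3-formyl-2-({(3S)-6-formyl-5,7-dihydroxy-1-oxo-3-[(1S)-1-phenylethoxy]-1,3-dihydro-2-benzofuran-4-yl}oxy)-6-methylbenzoic acid
Conditions: Pd(PPh3)4 (5 mol%), p-TolSO2Na (1.3 equiv), THF–MeOH, rt; 0.1 M HCl
Reagents that add atoms: none
Why: In this Tsuji–Trost deallylation zerovalent palladium ionises the allyl ester and the soft sulfinate traps the allyl unit irreversibly under neutral conditions that touch neither the aldehydes, the benzyl ether nor the acetal stereocentre.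

Step 16
Reactants: 28 seco acid (3S,1'S)
Product: 30 (1S)-10-(benzyloxy)-4-hydroxy-8-methyl-3,7-dioxo-1-[(1S)-1-phenylethoxy]-1,3-dihydro-7H-isobenzofuro[4,5-b][1,4]benzodioxepine-5,11-dicarbaldehyde, via O-acylisourea 29 (not isolated)
Conditions: DCC (1.5 equiv), DMAP (0.3 equiv), DMAP·HCl (0.3 equiv), CH2Cl2 (2 mM), rt
Reagents that add atoms: none
Why: This is a Steglich/Keck-type carbodiimide lactonisation at high dilution in which only the 5-OH next to the ether oxygen can reach the activated acyl group (seven-membered transition state), the buffered DMAP suppresses the N-acylurea shift, and the 7-OH is chelated between two carbonyl groups and too remote to compete.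

Step 17
Reactants: 30 protected depsidone (1S,1'S)
Product: 31 (1S)-1,4,10-trihydroxy-8-methyl-3,7-dioxo-1,3-dihydro-7H-isobenzofuro[4,5-b][1,4]benzodioxepine-5,11-dicarbaldehyde (target)
Conditions: H2 (1 atm), 10% Pd/C, EtOAc, 0–10 °C, stopped at full conversion; filter, concentrate below 10 °C, crystallise from cold acetone–hexane
Reagents that add atoms: none
Why: Catalytic hydrogenolysis cleaves only the two PhC–O bonds (O–CH2Ph and O–CH(CH3)Ph), so the oxygen stays on the lactol carbon and the (S) configuration is retained, while the hydrogen-bonded aryl aldehydes and both lactones survive the short neutral exposure.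

## Compound list
1 | 2,2,6-trimethyl-4H-1,3-dioxin-4-one | CC1=CC(=O)OC(C)(C)O1 | starting material
2 | (benzyloxy)acetyl chloride | O=C(Cl)COCc1ccccc1 | starting material
3 | lithium dienolate of 1 | [Li+].C=C1C=C([O-])OC(C)(C)O1 | intermediate
4 | 6-[3-(benzyloxy)-2-oxopropyl]-2,2-dimethyl-4H-1,3-dioxin-4-one | CC1(C)OC(=O)C=C(CC(=O)COCc2ccccc2)O1 | intermediate
5 | methyl 2,2-dimethoxyacetate | COC(OC)C(=O)OC | starting material
6 | dilithium dianion of 4 | [Li+].[Li+].CC1(C)OC(=O)C=C(C=C([O-])[CH-]OCc2ccccc2)O1 | intermediate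
7 | 6-[3-(benzyloxy)-5,5-dimethoxy-2,4-dioxopentyl]-2,2-dimethyl-4H-1,3-dioxin-4-one (enolisable centre, racemic) | CC1(C)OC(=O)C=C(CC(=O)C(OCc2ccccc2)C(=O)C(OC)OC)O1 | intermediate
8 | 6-(benzyloxy)-5-(dimethoxymethyl)-5-hydroxy-2,2-dimethyl-5,8-dihydro-4H-1,3-benzodioxine-4,7(6H)-dione (cyclic aldol, isomer mixture) | CC1(C)OC(=O)C2=C(O1)CC(=O)C(OCc1ccccc1)C2(O)C(OC)OC | intermediate
9 | 6-(benzyloxy)-5-(dimethoxymethyl)-7-hydroxy-2,2-dimethyl-4H-1,3-benzodioxin-4-one | CC1(C)OC(=O)c2c(O1)cc(O)c(OCc1ccccc1)c2C(OC)OC | intermediate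
10 | 6-(benzyloxy)-5-(dimethoxymethyl)-7-hydroxy-8-(hydroxymethyl)-2,2-dimethyl-4H-1,3-benzodioxin-4-one | CC1(C)OC(=O)c2c(O1)c(CO)c(O)c(OCc1ccccc1)c2C(OC)OC | intermediate
11 | 6-(benzyloxy)-5-(dimethoxymethyl)-7-hydroxy-2,2-dimethyl-4-oxo-4H-1,3-benzodioxine-8-carbaldehyde | CC1(C)OC(=O)c2c(O1)c(C=O)c(O)c(OCc1ccccc1)c2C(OC)OC | intermediate
12 | 5-(dimethoxymethyl)-6,7-dihydroxy-2,2-dimethyl-4-oxo-4H-1,3-benzodioxine-8-carbaldehyde | CC1(C)OC(=O)c2c(O1)c(C=O)c(O)c(O)c2C(OC)OC | intermediate
13 | 6,7-dihydroxy-2,2-dimethyl-4-oxo-4H-1,3-benzodioxine-5,8-dicarbaldehyde | CC1(C)OC(=O)c2c(O1)c(C=O)c(O)c(O)c2C=O | intermediate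
14 | rac-3,4,5,7-tetrahydroxy-1-oxo-1,3-dihydro-2-benzofuran-6-carbaldehyde | O=Cc1c(O)c(O)c2C(O)OC(=O)c2c1O | intermediate
15 | (S)-1-phenylethanol | C[C@H](O)c1ccccc1 | starting material
16 | 4,5,7-trihydroxy-1-oxo-3-[(1S)-1-phenylethoxy]-1,3-dihydro-2-benzofuran-6-carbaldehyde, C-3 epimer mixture | O=Cc1c(O)c(O)c2C(O[C@@H](C)c3ccccc3)OC(=O)c2c1O | intermediate
17 | 3-fluoro-5-methylphenol | Cc1cc(O)cc(F)c1 | starting material
18 | 1-(benzyloxy)-3-fluoro-5-methylbenzene | Cc1cc(F)cc(OCc2ccccc2)c1 | intermediate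
19 | 5-(benzyloxy)-2-bromo-1-fluoro-3-methylbenzene | Cc1cc(OCc2ccccc2)cc(F)c1Br | intermediate
20 | [6-(benzyloxy)-3-bromo-2-fluoro-4-methylphenyl]lithium | [Li]c1c(F)c(Br)c(C)cc1OCc1ccccc1 | intermediate
21 | 6-(benzyloxy)-3-bromo-2-fluoro-4-methylbenzaldehyde | Cc1cc(OCc2ccccc2)c(C=O)c(F)c1Br | intermediate
22 | 1-(benzyloxy)-4-bromo-2-(dimethoxymethyl)-3-fluoro-5-methylbenzene | Cc1cc(OCc2ccccc2)c(C(OC)OC)c(F)c1Br | intermediate
23 | [4-(benzyloxy)-3-(dimethoxymethyl)-2-fluoro-6-methylphenyl]lithium | [Li]c1c(C)cc(OCc2ccccc2)c(C(OC)OC)c1F | intermediate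
24 | lithium 4-(benzyloxy)-3-(dimethoxymethyl)-2-fluoro-6-methylbenzoate | [Li+].Cc1cc(OCc2ccccc2)c(C(OC)OC)c(F)c1C([O-])=O | intermediate
25 | 4-(benzyloxy)-2-fluoro-3-formyl-6-methylbenzoic acid | Cc1cc(OCc2ccccc2)c(C=O)c(F)c1C(=O)O | intermediate
26 | allyl 4-(benzyloxy)-2-fluoro-3-formyl-6-methylbenzoate | Cc1cc(OCc2ccccc2)c(C=O)c(F)c1C(=O)OCC=C | intermediate
27 | allyl 4-(benzyloxy)-3-formyl-2-({(3S)-6-formyl-5,7-dihydroxy-1-oxo-3-[(1S)-1-phenylethoxy]-1,3-dihydro-2-benzofuran-4-yl}oxy)-6-methylbenzoate | Cc1cc(OCc4ccccc4)c(C=O)c(c1C(=O)OCC=C)Oc1c(O)c(C=O)c(O)c2c1[C@@H](O[C@@H](C)c1ccccc1)OC2=O | intermediate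
28 | 4-(benzyloxy)-3-formyl-2-({(3S)-6-formyl-5,7-dihydroxy-1-oxo-3-[(1S)-1-phenylethoxy]-1,3-dihydro-2-benzofuran-4-yl}oxy)-6-methylbenzoic acid | Cc1cc(OCc4ccccc4)c(C=O)c(c1C(=O)O)Oc1c(O)c(C=O)c(O)c2c1[C@@H](O[C@@H](C)c1ccccc1)OC2=O | intermediate
29 | O-acylisourea of 28 formed by DCC | Cc1cc(OCc4ccccc4)c(C=O)c(c1C(=O)OC(=NC5CCCCC5)NC5CCCCC5)Oc1c(O)c(C=O)c(O)c2c1[C@@H](O[C@@H](C)c1ccccc1)OC2=O | intermediate
30 | (1S)-10-(benzyloxy)-4-hydroxy-8-methyl-3,7-dioxo-1-[(1S)-1-phenylethoxy]-1,3-dihydro-7H-isobenzofuro[4,5-b][1,4]benzodioxepine-5,11-dicarbaldehyde | Cc1cc(OCc4ccccc4)c(C=O)c2c1C(=O)Oc1c(C=O)c(O)c3c(c1O2)[C@@H](O[C@@H](C)c1ccccc1)OC3=O | intermediate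
31 | (1S)-1,4,10-trihydroxy-8-methyl-3,7-dioxo-1,3-dihydro-7H-isobenzofuro[4,5-b][1,4]benzodioxepine-5,11-dicarbaldehyde | Cc1cc(O)c(C=O)c2c1C(=O)Oc1c(C=O)c(O)c3c(c1O2)[C@@H](O)OC3=O | target

## Step count
- Total step count: 17.
- Longest linear sequence: 11 steps (steps 1–7, then 14–17).
- The ring A branch runs 10 steps (steps 8–13, then 14–17).

## Steps most likely to fail

**Step 2.**
- Risk: acylation of the alkoxy-substituted dianion by an ester may stall through proton transfer, or give retro-Claisen products.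
- Fallback: it sets out from 4 and comes back at 7.
- Dianion 6 is added at −78 °C to dried 2,2-dimethoxyacetaldehyde, which is far more electrophilic than ester 5.
- This gives the aldol 6-[3-(benzyloxy)-4-hydroxy-5,5-dimethoxy-2-oxopentyl]-2,2-dimethyl-4H-1,3-dioxin-4-one F1.
- Dess–Martin periodinane in CH2Cl2 then oxidises it to 7. The C–C bond is thus made at the alcohol oxidation level and the diketone appears only afterwards.

**Step 14.**
- Risk: the tris-phenoxide of 16 may oxidise, lose its labile acetal, or arylate sluggishly.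
- Fallback: it sets out from 12 and 26 and comes back at 27.
- The SNAr is run earlier, on the catechol 12, which carries only two phenols and no labile acetal.
- This gives allyl 4-(benzyloxy)-2-{[5-(dimethoxymethyl)-8-formyl-7-hydroxy-2,2-dimethyl-4-oxo-4H-1,3-benzodioxin-6-yl]oxy}-3-formyl-6-methylbenzoate F2.
- Aqueous TFA then unmasks the lactol allyl 4-(benzyloxy)-3-formyl-2-[(6-formyl-3,5,7-trihydroxy-1-oxo-1,3-dihydro-2-benzofuran-4-yl)oxy]-6-methylbenzoate F3.
- PPTS-catalysed acetalisation of F3 with 15, followed by chromatographic separation of the now configurationally stable epimers, gives 27.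

**Step 17.**
- Risk: the aldehydes may be over-reduced, the secondary benzylic acetal may cleave slowly, or the freed lactol may epimerise on the catalyst.
- Fallback: it sets out from 30 and comes back at 31 without a new compound (F0).
- Hydrogenolysis is replaced by Lewis-acid heterolysis with BCl3 and pentamethylbenzene in CH2Cl2 at −78 °C.
- Both benzylic groups then leave as cations that the arene traps. The 1-phenylethyl cation is much more stable than an acyloxycarbenium ion on the electron-poor ring B.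
- The bond that breaks is therefore again O–CH(CH3)Ph and not the bond at the stereocentre. A cold buffered quench releases 31.

## Further compounds
F1 | step 2 | 6-[3-(benzyloxy)-4-hydroxy-5,5-dimethoxy-2-oxopentyl]-2,2-dimethyl-4H-1,3-dioxin-4-one (diastereomer mixture) | CC1(C)OC(=O)C=C(CC(=O)C(OCc2ccccc2)C(O)C(OC)OC)O1
F2 | step 14 | allyl 4-(benzyloxy)-2-{[5-(dimethoxymethyl)-8-formyl-7-hydroxy-2,2-dimethyl-4-oxo-4H-1,3-benzodioxin-6-yl]oxy}-3-formyl-6-methylbenzoate | Cc1cc(OCc4ccccc4)c(C=O)c(c1C(=O)OCC=C)Oc1c(O)c(C=O)c2OC(C)(C)OC(=O)c2c1C(OC)OC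
F3 | step 14 | allyl 4-(benzyloxy)-3-formyl-2-[(6-formyl-3,5,7-trihydroxy-1-oxo-1,3-dihydro-2-benzofuran-4-yl)oxy]-6-methylbenzoate (racemic lactol) | Cc1cc(OCc4ccccc4)c(C=O)c(c1C(=O)OCC=C)Oc1c(O)c(C=O)c(O)c2c1C(O)OC2=O
F0 | step 17 | none | none
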